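The numbers in the tables are calculated with made-up constants.

If a product is eaten by the same substrate that feeds it, I stop following its curve and count its lifetimes, fastest clock first. Here the gas phase is held while substrate goes to target and target meets more substrate to give side product.

| flask | substrate | gas phase | remark | time |
|---|---|---|---|---|
| Friday's | 0.11 M | 42 mM (held) | run made earlier |  |
| red | 0.10 M | 42 mM (held) |  | 30 h |
| teal | 0.20 M | 42 mM (held) |  | 30 h |
| amber | 0.40 M | 42 mM (held) |  | 30 h |
| blue | 0.80 M | 42 mM (held) |  | 30 h |
| violet | 1.5 M | 42 mM (held) |  | 30 h |

- Friday's (time / h: target / %, substrate / %): 1.33: 2.0, 98.5; 2.50: 3.0, 96.2; 4.00: 4.2, 92.8; 6.00: 4.6, 89.0; 10.0: 6.6, 80.0; 20.0: 6.6, 60.5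

(readings scatter by 0.5 percentage points)

- percentages count the substrate that a species holds: one side product counts as two
- at the start none of the gas is dissolved
- the earlier runs were read with a standard deviation of 0.5 percentage points
- steps that have been proposed: substrate + target -> side product; substrate + dissolved gas -> target; gas phase <-> dissolved gas; dissolved gas + target -> over-reacted product
- "hardly changes" means that all values lie within two and a half points (for a concentration: within two and a half percent of the largest)

* amount of target at the end, in percent of the substrate charged for red, teal, amber, blue, violet, in this order
* how that number moves from the first to the last of them (rises, then falls / hardly changes / falls all the way / falls, then rises / rises all the way)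

The fastest clock I can read is the gas. After 1.33 h, Friday's run already holds 2.0% of target, a making rate of 0.0150 h⁻¹ on the substrate, so I take the dissolved gas to be in by about that first reading. With the gas steady, the making of target is pseudo-first-order in substrate.

The next clock is the target. Friday's target reads 6.6% at 10.0 h and 6.6% at 20.0 h, so I call this flat level the ceiling T*, the target concentration at which making and loss balance, 7.26 mM. Meanwhile the substrate falls from 80.0% to 60.5%, a rate of 0.0279 h⁻¹, which is twice the early rate. That fits each new target taking a second substrate with it, so I put the making at 0.0140 h⁻¹, half of that fall. A target then lives about 5.91 h at Friday's 10.0 h. At full charge, that lifetime is 5.20 h in red, shorter than the 30 h run, and 0.346 h in violet.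

The slowest clock is the substrate, with a half-life of 24.8 h, so it is still falling at the end. I set over-reaction aside as an assumption, one that a flat level does not test. On that assumption making and loss both scale with substrate, so in my reckoning it cancels and I carry T* over to each charge. Dividing T* by each charge, I commit to 7.26%, 3.63%, 1.81%, 0.907% and 0.484%, falling all the way.

The forecast gives 7.1%, 3.6%, 1.75%, 0.8% and 0.39%, which falls all the way, holding that “target stays near 7 mM in every run”; its last point lies below mine. The flasks give 7.42%, 4.24%, 2.28%, 1.18% and 0.633%, which falls all the way.

    substrate + target → side product (k = 1.55 M⁻¹ h⁻¹)
    substrate + dissolved gas → target (k = 0.380 M⁻¹ h⁻¹)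
    gas phase ⇌ dissolved gas, rate k3*(csat - [dissolved gas]) (kL = 4.81 h⁻¹)
    dissolved gas + target → over-reacted product (k = 0.760 M⁻¹ h⁻¹)

In red at 30.0 h, target is made at 0.957 times the rate it is used, and it goes to side product 2.3 times as fast as to over-reacted product, so the step I set aside carries a real part of the loss. T* over the red charge gives 7.26% against 7.42%, and over the violet charge 0.484% against 0.633%, which is 9.49 mM of target.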